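**Strategy.** Ring C of the flavone is opened at C4–C4a, O1–C8a and O1–C2. Ring A has methoxy groups on C5, C6, C7 and C8, so C4a and C8a can come from the two triple-bond carbons of 3,4,5,6-tetramethoxybenzyne, whose mirror symmetry makes both orientations of addition identical. In one operation the aryne inserts into the C–O bond of an arylpropiolic acid (carboxylate oxygen to C8a, acyl carbon to C4a) and the freed phenoxide closes the pyranone onto the ynone. The precursors are a hexasubstituted 2-silylaryl triflate for ring A and a 3-arylpropiolic acid carrying ring B with its 3'-hydroxyl masked as a benzyl ether.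

Key step: step 12

Assumption: flavone numbering is used for the target (O1, C2, C3, C4, C4a, C5–C8, C8a; ring B primed), and common reagents and solvents are taken as purchased.

**Ring A fragment (aryne precursor)**

Step 1
Reactants: 1 2,3,4-trimethoxybenzaldehyde
Product: 3 2,3,4-trimethoxyphenol, via 2,3,4-trimethoxyphenyl formate 2 (not isolated)
Conditions: 30% aq. H2O2, H2SO4 (cat.), MeOH, rt
Reagents that add atoms: hydrogen peroxide, OO
Why: Acid-catalysed Dakin oxidation (a Baeyer–Villiger-type 1,2-aryl shift in the peroxide adduct of the aldehyde) is favoured by the electron-rich ring, and formate 2 is methanolysed as it forms.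

Step 2
Reactants: 3 2,3,4-trimethoxyphenol
Product: 4 1,2,3,4-tetramethoxybenzene
Conditions: MeI, K2CO3, acetone, reflux
Reagents that add atoms: iodomethane, CI
Why: Williamson ether synthesis on the single phenoxide is unambiguous.

Step 3
Reactants: 4 1,2,3,4-tetramethoxybenzene
Product: 7 2,3,4,5-tetramethoxyphenol, via 2,3,4,5-tetramethoxyphenyllithium 5 (not isolated), via dimethyl (2,3,4,5-tetramethoxyphenyl)boronate 6 (not isolated)
Conditions: n-BuLi, TMEDA, THF, 0 °C → rt; B(OMe)3, −78 °C → rt; then AcOH, 30% aq. H2O2, 0 °C → rt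
Reagents that add atoms: hydrogen peroxide, OO (the new phenolic oxygen); n-butyllithium, [Li]CCCC (lithium of 5 only); trimethyl borate, COB(OC)OC (boron and its methoxy groups in 6 only)
Why: Methoxy-directed ortho-lithiation can only take place at the two symmetry-equivalent ring CH positions of 4, and borylation followed by peroxide oxidation (1,2-shift of aryl from boron to oxygen) turns the C–Li bond into C–OH under conditions too mild to oxidise the ring.

Step 4
Reactants: 7 2,3,4,5-tetramethoxyphenol
Product: 8 2,3,4,5-tetramethoxyphenyl N-isopropylcarbamate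
Conditions: iPrNCO, Et3N (cat.), CH2Cl2, rt
Reagents that add atoms: isopropyl isocyanate, CC(C)N=C=O
Why: Amine-catalysed addition of the phenol to the isocyanate (carbamoylation) installs a group that directs ortho-metalation and can be removed later under mild base.

Step 5
Reactants: 8 2,3,4,5-tetramethoxyphenyl N-isopropylcarbamate
Product: 12 2,3,4,5-tetramethoxy-6-(trimethylsilyl)phenyl N-isopropylcarbamate, via N-silyl carbamate 9 (not isolated), via ortho-lithiated N-silyl carbamate 10 (not isolated), via N,C-bis(trimethylsilyl) carbamate 11 (not isolated)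
Conditions: TMSOTf, TMEDA, Et2O, 0 °C → rt; then n-BuLi, TMEDA, −78 °C; TMSCl, −78 °C → rt; aq. NaHSO4 work-up
Reagents that add atoms: chlorotrimethylsilane, C[Si](C)(C)Cl (ring silyl group); trimethylsilyl trifluoromethanesulfonate, C[Si](C)(C)OS(=O)(=O)C(F)(F)F (N-silyl group of 9, 10 and 11 only); n-butyllithium, [Li]CCCC (lithium of 10 only)
Why: Directed ortho-metalation: with the NH masked in situ as N–SiMe3, n-BuLi/TMEDA removes the only ring hydrogen, which lies between the carbamate and a methoxy group, and the aryllithium is silylated at −78 °C before an anionic Fries shift can set in; the N–Si bond is hydrolysed on acidic work-up.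

Step 6
Reactants: 12 2,3,4,5-tetramethoxy-6-(trimethylsilyl)phenyl N-isopropylcarbamate
Product: 14 2,3,4,5-tetramethoxy-6-(trimethylsilyl)phenyl trifluoromethanesulfonate, via 2,3,4,5-tetramethoxy-6-(trimethylsilyl)phenol 13 (not isolated)
Conditions: DBU, Et2NH, MeCN, 40 °C; then PhNTf2, rt
Reagents that add atoms: N-phenylbis(trifluoromethanesulfonimide), O=S(=O)(N(c1ccccc1)S(=O)(=O)C(F)(F)F)C(F)(F)F
Why: DBU triggers E1cB loss of isopropyl isocyanate from the secondary carbamate (trapped by Et2NH as a urea) and the phenoxide is sulfonylated in the same pot by PhNTf2, a triflating agent mild enough to leave the aryl–silicon bond intact.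

**Ring B fragment (arylpropiolic acid)**

Step 7
Reactants: 15 1,2,4-trimethoxybenzene
Product: 18 2,3,6-trimethoxyphenol, via 2,3,6-trimethoxyphenyllithium 16 (not isolated), via dimethyl (2,3,6-trimethoxyphenyl)boronate 17 (not isolated)
Conditions: n-BuLi, THF, 0 °C → rt; B(OMe)3, −78 °C → rt; then AcOH, 30% aq. H2O2, 0 °C → rt
Reagents that add atoms: hydrogen peroxide, OO (the new phenolic oxygen); n-butyllithium, [Li]CCCC (lithium of 16 only); trimethyl borate, COB(OC)OC (boron and its methoxy groups in 17 only)
Why: The hydrogen at C3 of 15 is flanked by two methoxy groups and is removed selectively (cooperative directed ortho-lithiation); borylation and peroxide oxidation then deliver the phenol.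

Step 8
Reactants: 18 2,3,6-trimethoxyphenol
Product: 19 2,3,6-trimethoxyphenyl acetate
Conditions: Ac2O, pyridine, DMAP (cat.), CH2Cl2, rt
Reagents that add atoms: acetic anhydride, CC(=O)OC(C)=O
Why: DMAP-catalysed O-acetylation converts the strongly para-directing hydroxyl into a weakly donating acyloxy group for the halogenation that follows.

Step 9
Reactants: 19 2,3,6-trimethoxyphenyl acetate
Product: 20 3-iodo-2,5,6-trimethoxyphenyl acetate
Conditions: NIS, TFA (cat.), MeCN, 0 °C → rt, dark
Reagents that add atoms: N-iodosuccinimide, O=C1CCC(=O)N1I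
Why: Electrophilic aromatic iodination with acid-activated NIS should take place at C5 of 19, which is para to the 2-methoxy and ortho to the 6-methoxy group, since C4 is para only to the weakly donating acetoxy group.

Step 10
Reactants: 20 3-iodo-2,5,6-trimethoxyphenyl acetate
Product: 22 3-(benzyloxy)-1-iodo-2,4,5-trimethoxybenzene, via 3-iodo-2,5,6-trimethoxyphenol 21 (not isolated)
Conditions: K2CO3, MeOH, rt; concentrate; then BnBr, K2CO3, DMF, rt
Reagents that add atoms: benzyl bromide, BrCc1ccccc1
Why: Methanolysis of the aryl acetate and Williamson benzylation of the resulting phenoxide are run in sequence; the benzyl ether withstands base, fluoride and palladium coupling and is removable by hydrogenolysis.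

Step 11
Reactants: 22 3-(benzyloxy)-1-iodo-2,4,5-trimethoxybenzene; 23 propiolic acid
Product: 24 3-[3-(benzyloxy)-2,4,5-trimethoxyphenyl]prop-2-ynoic acid
Conditions: Pd(PPh3)4 (zerovalent palladium, cat.), DBU, DMSO, 35 °C; then cold 1 M HCl
Reagents that add atoms: none
Why: Copper-free Sonogashira coupling of the aryl iodide with the terminal C–H of propiolic acid (present as its DBU carboxylate) proceeds near ambient temperature, where the arylpropiolic acid does not lose CO2.

**Union and completion**

Step 12
Reactants: 14 2,3,4,5-tetramethoxy-6-(trimethylsilyl)phenyl trifluoromethanesulfonate; 24 3-[3-(benzyloxy)-2,4,5-trimethoxyphenyl]prop-2-ynoic acid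
Product: 29 2-[3-(benzyloxy)-2,4,5-trimethoxyphenyl]-5,6,7,8-tetramethoxy-4H-chromen-4-one, via 3,4,5,6-tetramethoxybenzyne 25 (not isolated), via O-aryl ester aryl anion 26 (not isolated), via benzoxetene alkoxide 27 (not isolated), via ortho-acyl phenoxide ynone 28 (not isolated)
Conditions: 14 (1.5 equiv), CsF (4 equiv), THF, sealed tube, 125 °C
Reagents that add atoms: none
Why: Fluoride attacks silicon in 14 and triflate departs to give the mirror-symmetric aryne 25, which is attacked by the carboxylate oxygen of 24 (caesium salt) to give aryl anion 26. The anion adds to its own ester carbonyl (4-exo-trig) to give the strained four-membered alkoxide 27, whose ring opening completes an O-to-C acyl shift and leaves phenoxide 28, so that C8a–O1 and C4a–C4 are both in place. The phenoxide then adds to the β-carbon of the aryl ynone in a 6-endo-dig oxa-Michael closure (O1–C2) and protonation at C3 gives ring C, the only ring formed. The closest known reaction type is the formal insertion of arynes from 2-silylaryl triflates into the C–O bond of carboxylic acids, which with arylpropiolic acids is known to deliver flavones; here it is applied to a tetraoxygenated aryne. No stereocentre is created, and regiochemistry of the aryne addition is not an issue because the two aryne carbons of 25 are equivalent and both are activated by a neighbouring methoxy group. The selectivities needed are acyl transfer over proton quench of 26, secured by the aprotic medium, the ionised acid and the carbonyl held next to the anion, and 6-endo over 5-exo closure, secured by the polarisation of the ynone and the stability of the chromone.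

Step 13
Reactants: 29 2-[3-(benzyloxy)-2,4,5-trimethoxyphenyl]-5,6,7,8-tetramethoxy-4H-chromen-4-one
Product: 30 agehoustin C
Conditions: H2 (1 atm), 10% Pd/C, EtOAc–MeOH, rt
Reagents that add atoms: none
Why: Catalytic hydrogenolysis cleaves the benzylic C–O bond under conditions (1 atm H2, rt) that leave the chromone C2=C3 bond, a doubly conjugated vinylogous ester, and the aryl methyl ethers untouched.

**Compound list**

1 | 2,3,4-trimethoxybenzaldehyde | COc1ccc(C=O)c(OC)c1OC | starting material
2 | 2,3,4-trimethoxyphenyl formate | COc1ccc(OC=O)c(OC)c1OC | intermediate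
3 | 2,3,4-trimethoxyphenol | COc1ccc(O)c(OC)c1OC | intermediate
4 | 1,2,3,4-tetramethoxybenzene | COc1ccc(OC)c(OC)c1OC | intermediate
5 | 2,3,4,5-tetramethoxyphenyllithium | [Li]c1cc(OC)c(OC)c(OC)c1OC | intermediate
6 | dimethyl (2,3,4,5-tetramethoxyphenyl)boronate | COB(OC)c1cc(OC)c(OC)c(OC)c1OC | intermediate
7 | 2,3,4,5-tetramethoxyphenol | COc1cc(O)c(OC)c(OC)c1OC | intermediate
8 | 2,3,4,5-tetramethoxyphenyl N-isopropylcarbamate | CC(C)NC(=O)Oc1cc(OC)c(OC)c(OC)c1OC | intermediate
9 | 2,3,4,5-tetramethoxyphenyl N-isopropyl-N-(trimethylsilyl)carbamate | CC(C)N([Si](C)(C)C)C(=O)Oc1cc(OC)c(OC)c(OC)c1OC | intermediate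
10 | 2-lithio-3,4,5,6-tetramethoxyphenyl N-isopropyl-N-(trimethylsilyl)carbamate | CC(C)N([Si](C)(C)C)C(=O)Oc1c([Li])c(OC)c(OC)c(OC)c1OC | intermediate
11 | 2,3,4,5-tetramethoxy-6-(trimethylsilyl)phenyl N-isopropyl-N-(trimethylsilyl)carbamate | CC(C)N([Si](C)(C)C)C(=O)Oc1c([Si](C)(C)C)c(OC)c(OC)c(OC)c1OC | intermediate
12 | 2,3,4,5-tetramethoxy-6-(trimethylsilyl)phenyl N-isopropylcarbamate | CC(C)NC(=O)Oc1c([Si](C)(C)C)c(OC)c(OC)c(OC)c1OC | intermediate
13 | 2,3,4,5-tetramethoxy-6-(trimethylsilyl)phenol (present as its DBU salt) | Oc1c([Si](C)(C)C)c(OC)c(OC)c(OC)c1OC | intermediate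
14 | 2,3,4,5-tetramethoxy-6-(trimethylsilyl)phenyl trifluoromethanesulfonate | COc1c([Si](C)(C)C)c(OS(=O)(=O)C(F)(F)F)c(OC)c(OC)c1OC | intermediate
15 | 1,2,4-trimethoxybenzene | COc1ccc(OC)c(OC)c1 | starting material
16 | 2,3,6-trimethoxyphenyllithium | [Li]c1c(OC)ccc(OC)c1OC | intermediate
17 | dimethyl (2,3,6-trimethoxyphenyl)boronate | COB(OC)c1c(OC)ccc(OC)c1OC | intermediate
18 | 2,3,6-trimethoxyphenol | COc1ccc(OC)c(O)c1OC | intermediate
19 | 2,3,6-trimethoxyphenyl acetate | CC(=O)Oc1c(OC)ccc(OC)c1OC | intermediate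
20 | 3-iodo-2,5,6-trimethoxyphenyl acetate | CC(=O)Oc1c(OC)c(I)cc(OC)c1OC | intermediate
21 | 3-iodo-2,5,6-trimethoxyphenol (present as its potassium salt) | Oc1c(OC)c(I)cc(OC)c1OC | intermediate
22 | 3-(benzyloxy)-1-iodo-2,4,5-trimethoxybenzene | COc1cc(I)c(OC)c(OCc2ccccc2)c1OC | intermediate
23 | propiolic acid | C#CC(=O)O | starting material
24 | 3-[3-(benzyloxy)-2,4,5-trimethoxyphenyl]prop-2-ynoic acid | COc1cc(C#CC(=O)O)c(OC)c(OCc2ccccc2)c1OC | intermediate
25 | 3,4,5,6-tetramethoxybenzyne | COC1=C(OC)C(OC)=C(OC)C#C1 | intermediate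
26 | 2-{[3-(3-benzyloxy-2,4,5-trimethoxyphenyl)prop-2-ynoyl]oxy}-3,4,5,6-tetramethoxyphenyl anion (caesium counter-ion not drawn) | COc1cc(C#CC(=O)Oc2[c-]c(OC)c(OC)c(OC)c2OC)c(OC)c(OCc3ccccc3)c1OC | intermediate
27 | 2-[(3-benzyloxy-2,4,5-trimethoxyphenyl)ethynyl]-3,4,5,6-tetramethoxy-2H-benzo[b]oxet-2-olate (caesium counter-ion not drawn) | [O-]C1(C#Cc2cc(OC)c(OC)c(OCc3ccccc3)c2OC)Oc2c(OC)c(OC)c(OC)c(OC)c12 | intermediate
28 | 2-[3-(3-benzyloxy-2,4,5-trimethoxyphenyl)prop-2-ynoyl]-3,4,5,6-tetramethoxyphenolate (caesium counter-ion not drawn) | [O-]c1c(OC)c(OC)c(OC)c(OC)c1C(=O)C#Cc1cc(OC)c(OC)c(OCc2ccccc2)c1OC | intermediate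
29 | 2-[3-(benzyloxy)-2,4,5-trimethoxyphenyl]-5,6,7,8-tetramethoxy-4H-chromen-4-one (3'-O-benzyl agehoustin C) | COc1cc(-c2cc(=O)c3c(OC)c(OC)c(OC)c(OC)c3o2)c(OC)c(OCc2ccccc2)c1OC | intermediate
30 | agehoustin C, 2-(3-hydroxy-2,4,5-trimethoxyphenyl)-5,6,7,8-tetramethoxy-4H-chromen-4-one | COc1cc(-c2cc(=O)c3c(OC)c(OC)c(OC)c(OC)c3o2)c(OC)c(O)c1OC | target

**Totals**

Total step count: 13. Longest linear sequence: 8 steps (steps 1–6, then 12 and 13, from 1). The ring B branch contributes 5 steps (7–11) before the union.

**Steps most likely to fail**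

1. Step 12. Aryl anion 26 may pick up a proton before the acyl shift, so that the sequence stalls at the aryl ester, or the caesium salt of 24 may lose CO2 at 125 °C before it meets the aryne. The fallback sets out from 7 and 22 and returns at 29. Phenol 7 is C-acetylated at its only free ring position (AcOH, BF3·OEt2, 90 °C, Friedel–Crafts/Fries type) to give 1-(2-hydroxy-3,4,5,6-tetramethoxyphenyl)ethan-1-one F1. Iodide 22 undergoes iodine–magnesium exchange (iPrMgCl·LiCl, THF, −20 °C → rt) to [3-(benzyloxy)-2,4,5-trimethoxyphenyl]magnesium chloride F2, which is formylated with DMF to 3-(benzyloxy)-2,4,5-trimethoxybenzaldehyde F3. Claisen–Schmidt condensation of the ketone with the aldehyde (KOH, EtOH, rt) should give (E)-3-[3-(benzyloxy)-2,4,5-trimethoxyphenyl]-1-(2-hydroxy-3,4,5,6-tetramethoxyphenyl)prop-2-en-1-one F4, and oxidative cyclisation of this 2'-hydroxychalcone (I2 cat., DMSO, 120 °C) should give 29.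

2. Step 9. Iodination may spread over both open ring positions of 19 (C5 and C4), because each has an ortho methoxy group and the 2-methoxy group, crowded on both sides, is a weakened para donor. The fallback sets out from 15 and returns at 22; it fixes the halogen position with a silicon placeholder before the hydroxyl is introduced. Compound 15 is brominated at C5, its uniquely activated position (NBS, MeCN, rt), to 1-bromo-2,4,5-trimethoxybenzene F5. Bromine–lithium exchange (n-BuLi, THF, −78 °C) gives 2,4,5-trimethoxyphenyllithium F6, and TMSCl converts it into trimethyl(2,4,5-trimethoxyphenyl)silane F7. Lithiation between the two flanking methoxy groups (n-BuLi, THF, 0 °C) gives (3-lithio-2,4,5-trimethoxyphenyl)trimethylsilane F8, B(OMe)3 gives dimethyl [2,3,6-trimethoxy-5-(trimethylsilyl)phenyl]boronate F9, and NaOH/H2O2 gives 2,3,6-trimethoxy-5-(trimethylsilyl)phenol F10. Benzylation (BnBr, K2CO3, DMF) gives [3-(benzyloxy)-2,4,5-trimethoxyphenyl]trimethylsilane F11, and ipso-iododesilylation (ICl, CH2Cl2, −78 → 0 °C) should give 22.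

3. Step 5. The ortho-lithiated carbamate 10 may undergo anionic Fries migration of the carbamoyl group, or the crowded aryllithium may be silylated incompletely. The fallback sets out from 7 and returns at 13, and from there at 14. Phenol 7 is brominated at its one free position (NBS, CH2Cl2, −78 → 0 °C) to 2-bromo-3,4,5,6-tetramethoxyphenol F12 and silylated on oxygen (HMDS, THF, reflux) to (2-bromo-3,4,5,6-tetramethoxyphenoxy)trimethylsilane F13. With n-BuLi (THF, −78 °C), bromine–lithium exchange gives (2-lithio-3,4,5,6-tetramethoxyphenoxy)trimethylsilane F14, and a 1,3-shift of silicon from oxygen to carbon (retro-Brook) then gives the lithium salt of 13. Tf2O added to the same flask should convert it into 14.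

**Further compounds**

F1 | step 12 | 1-(2-hydroxy-3,4,5,6-tetramethoxyphenyl)ethan-1-one | CC(=O)c1c(O)c(OC)c(OC)c(OC)c1OC
F2 | step 12 | [3-(benzyloxy)-2,4,5-trimethoxyphenyl]magnesium chloride | COc1cc([Mg]Cl)c(OC)c(OCc2ccccc2)c1OC
F3 | step 12 | 3-(benzyloxy)-2,4,5-trimethoxybenzaldehyde | COc1cc(C=O)c(OC)c(OCc2ccccc2)c1OC
F4 | step 12 | (E)-3-[3-(benzyloxy)-2,4,5-trimethoxyphenyl]-1-(2-hydroxy-3,4,5,6-tetramethoxyphenyl)prop-2-en-1-one | COc1cc(/C=C/C(=O)c2c(O)c(OC)c(OC)c(OC)c2OC)c(OC)c(OCc2ccccc2)c1OC
F5 | step 9 | 1-bromo-2,4,5-trimethoxybenzene | COc1cc(OC)c(OC)cc1Br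
F6 | step 9 | 2,4,5-trimethoxyphenyllithium | [Li]c1cc(OC)c(OC)cc1OC
F7 | step 9 | trimethyl(2,4,5-trimethoxyphenyl)silane | COc1cc(OC)c(OC)cc1[Si](C)(C)C
F8 | step 9 | (3-lithio-2,4,5-trimethoxyphenyl)trimethylsilane | COc1c([Li])c(OC)c(OC)cc1[Si](C)(C)C
F9 | step 9 | dimethyl [2,3,6-trimethoxy-5-(trimethylsilyl)phenyl]boronate | COB(OC)c1c(OC)c(OC)cc([Si](C)(C)C)c1OC
F10 | step 9 | 2,3,6-trimethoxy-5-(trimethylsilyl)phenol | COc1c(O)c(OC)c(OC)cc1[Si](C)(C)C
F11 | step 9 | [3-(benzyloxy)-2,4,5-trimethoxyphenyl]trimethylsilane | COc1cc([Si](C)(C)C)c(OC)c(OCc2ccccc2)c1OC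
F12 | step 5 | 2-bromo-3,4,5,6-tetramethoxyphenol | Oc1c(Br)c(OC)c(OC)c(OC)c1OC
F13 | step 5 | (2-bromo-3,4,5,6-tetramethoxyphenoxy)trimethylsilane | C[Si](C)(C)Oc1c(Br)c(OC)c(OC)c(OC)c1OC
F14 | step 5 | (2-lithio-3,4,5,6-tetramethoxyphenoxy)trimethylsilane | C[Si](C)(C)Oc1c([Li])c(OC)c(OC)c(OC)c1OC
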